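**Assumption:** the target has no stereocentre and no stable chiral axis, so it is made as the one achiral compound. Compounds 1 and 4 are taken as commercial.

**Retrosynthetic overview**
- The free OH on the tribromo ring comes from a formyl group (Dakin-type Baeyer–Villiger oxidation of aldehyde 7).
- The diaryl ether C–O bond comes from SNAr of phenol 6 on the ortho-fluorobenzaldehyde 3.
- 3 comes from double electrophilic bromination of 4-bromo-2-fluorobenzaldehyde 1; 6 comes from Dakin oxidation of 3,5-dibromo-2-methoxybenzaldehyde 4.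
- No ring is built: both benzene rings are bought, and all five bromines are in place before the ether bond is made.

**Route**

Step 1
Reactants: 1 4-bromo-2-fluorobenzaldehyde
Product: 3 3,4,5-tribromo-2-fluorobenzaldehyde, via 4,5-dibromo-2-fluorobenzaldehyde 2 (not isolated)
Conditions: NBS (2.4 equiv), conc. H2SO4, 60 °C
Reagents that add atoms: N-bromosuccinimide, O=C1CCC(=O)N1Br
Why: Electrophilic aromatic bromination in strong acid; C5 and then C3 are each ortho/para to F, ortho to the C4 bromine and meta to the protonated formyl group, so all directing effects agree and C6 is left alone.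

Step 2
Reactants: 4 3,5-dibromo-2-methoxybenzaldehyde
Product: 6 3,5-dibromo-2-methoxyphenol, via 3,5-dibromo-2-methoxyphenyl formate 5 (not isolated)
Conditions: mCPBA, CH2Cl2, rt; then HCl (cat.), MeOH, rt
Reagents that add atoms: mCPBA, O=C(OO)c1cccc(Cl)c1
Why: Dakin-type Baeyer–Villiger oxidation; the ortho-methoxy aryl group migrates in the Criegee adduct to give the formate, which methanolysis cleaves to the phenol.

Step 3
Reactants: 3 3,4,5-tribromo-2-fluorobenzaldehyde; 6 3,5-dibromo-2-methoxyphenol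
Product: 7 3,4,5-tribromo-2-(3,5-dibromo-2-methoxyphenoxy)benzaldehyde
Conditions: K2CO3, DMF, 80 °C
Reagents that add atoms: none
Why: SNAr (addition–elimination); the phenoxide of 6 displaces the fluoride ortho to the formyl group, which is far more labile than any C–Br bond, so the five bromines stay in place.

Step 4
Reactants: 7 3,4,5-tribromo-2-(3,5-dibromo-2-methoxyphenoxy)benzaldehyde
Product: 9 3,4,5-tribromo-2-(3,5-dibromo-2-methoxyphenoxy)phenol, via aryl formate 8 (not isolated)
Conditions: mCPBA, CH2Cl2, 40 °C; then HCl (cat.), MeOH, rt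
Reagents that add atoms: mCPBA, O=C(OO)c1cccc(Cl)c1
Why: Dakin-type Baeyer–Villiger oxidation; the ortho-aryloxy aryl group migrates to give formate 8, and acid-catalysed methanolysis frees the phenol without touching the methyl ether or the aryl bromides.

**Compound list**
1 | 4-bromo-2-fluorobenzaldehyde | O=Cc1ccc(Br)cc1F | starting material
2 | 4,5-dibromo-2-fluorobenzaldehyde | O=Cc1cc(Br)c(Br)cc1F | intermediate
3 | 3,4,5-tribromo-2-fluorobenzaldehyde | O=Cc1cc(Br)c(Br)c(Br)c1F | intermediate
4 | 3,5-dibromo-2-methoxybenzaldehyde | COc1c(Br)cc(Br)cc1C=O | starting material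
5 | 3,5-dibromo-2-methoxyphenyl formate | COc1c(Br)cc(Br)cc1OC=O | intermediate
6 | 3,5-dibromo-2-methoxyphenol | COc1c(Br)cc(Br)cc1O | intermediate
7 | 3,4,5-tribromo-2-(3,5-dibromo-2-methoxyphenoxy)benzaldehyde | COc1c(Br)cc(Br)cc1Oc1c(C=O)cc(Br)c(Br)c1Br | intermediate
8 | 3,4,5-tribromo-2-(3,5-dibromo-2-methoxyphenoxy)phenyl formate | COc1c(Br)cc(Br)cc1Oc1c(OC=O)cc(Br)c(Br)c1Br | intermediate
9 | 3,4,5-tribromo-2-(3,5-dibromo-2-methoxyphenoxy)phenol | COc1c(Br)cc(Br)cc1Oc1c(O)cc(Br)c(Br)c1Br | target

**Total step count:** 4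
**Longest linear sequence:** 3 steps (1 → 3 → 7 → 9, or 4 → 6 → 7 → 9)

**Three steps most likely to fail**

Step 1 (second bromination at the position flanked by F and Br may stall or the aldehyde may be oxidised). The fallback sets out from 1 and comes back at 3. It installs the hindered bromine by directed ortho-metalation instead of electrophilic substitution. Compound 1 is protected with ethylene glycol (TsOH cat., toluene, Dean–Stark) as 2-(4-bromo-2-fluorophenyl)-1,3-dioxolane F1. LDA in THF at −78 °C removes the proton between F and Br to give [6-bromo-2-fluoro-3-(1,3-dioxolan-2-yl)phenyl]lithium F2. Quenching with 1,2-dibromotetrachloroethane gives 2-(3,4-dibromo-2-fluorophenyl)-1,3-dioxolane F3. Aqueous HCl in THF releases 3,4-dibromo-2-fluorobenzaldehyde F4. One easy bromination (NBS 1.1 equiv, conc. H2SO4, rt) at the position para to F and meta to CHO then gives 3.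

Step 4 (on this electron-poor, hindered aldehyde, hydride migration to the benzoic acid may compete with aryl migration). The fallback sets out from 7 and comes back at 9. It replaces the formyl hydrogen by methyl so that no hydride can migrate. MeMgBr in THF at −78 °C gives racemic 1-[3,4,5-tribromo-2-(3,5-dibromo-2-methoxyphenoxy)phenyl]ethan-1-ol F9. Dess–Martin oxidation gives 1-[3,4,5-tribromo-2-(3,5-dibromo-2-methoxyphenoxy)phenyl]ethan-1-one F10. Baeyer–Villiger oxidation with trifluoroperacetic acid (TFAA, urea·H2O2, Na2HPO4, CH2Cl2) gives 3,4,5-tribromo-2-(3,5-dibromo-2-methoxyphenoxy)phenyl acetate F11, since aryl migrates in preference to methyl. K2CO3 in MeOH then gives 9.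

Step 3 (the fluoride is flanked by CHO and Br, and the aldehyde may not tolerate hot carbonate and phenoxide). The fallback sets out from 3 and comes back at 7. It carries the activating group as a small, base-stable nitrile and regenerates the aldehyde only after the ether bond is made. Compound 3 with NH2OH·HCl and HCO2Na in HCO2H at 100 °C gives (E)-3,4,5-tribromo-2-fluorobenzaldehyde oxime F5, which dehydrates in the same pot to 3,4,5-tribromo-2-fluorobenzonitrile F6. SNAr with 6 (K2CO3, DMSO, 70 °C) gives 3,4,5-tribromo-2-(3,5-dibromo-2-methoxyphenoxy)benzonitrile F7. DIBAL-H in toluene at −78 °C gives, after protonation, 1-[3,4,5-tribromo-2-(3,5-dibromo-2-methoxyphenoxy)phenyl]methanimine F8, which aqueous HCl hydrolyses to 7.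

**Further compounds**
F1 | step 1 | 2-(4-bromo-2-fluorophenyl)-1,3-dioxolane | Fc1cc(Br)ccc1C1OCCO1
F2 | step 1 | [6-bromo-2-fluoro-3-(1,3-dioxolan-2-yl)phenyl]lithium | [Li]c1c(F)c(C2OCCO2)ccc1Br
F3 | step 1 | 2-(3,4-dibromo-2-fluorophenyl)-1,3-dioxolane | Fc1c(Br)c(Br)ccc1C1OCCO1
F4 | step 1 | 3,4-dibromo-2-fluorobenzaldehyde | O=Cc1ccc(Br)c(Br)c1F
F5 | step 3 | (E)-3,4,5-tribromo-2-fluorobenzaldehyde oxime | O/N=C/c1cc(Br)c(Br)c(Br)c1F
F6 | step 3 | 3,4,5-tribromo-2-fluorobenzonitrile | N#Cc1cc(Br)c(Br)c(Br)c1F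
F7 | step 3 | 3,4,5-tribromo-2-(3,5-dibromo-2-methoxyphenoxy)benzonitrile | COc1c(Br)cc(Br)cc1Oc1c(C#N)cc(Br)c(Br)c1Br
F8 | step 3 | 1-[3,4,5-tribromo-2-(3,5-dibromo-2-methoxyphenoxy)phenyl]methanimine | COc1c(Br)cc(Br)cc1Oc1c(C=N)cc(Br)c(Br)c1Br
F9 | step 4 | rac-1-[3,4,5-tribromo-2-(3,5-dibromo-2-methoxyphenoxy)phenyl]ethan-1-ol | COc1c(Br)cc(Br)cc1Oc1c(C(C)O)cc(Br)c(Br)c1Br
F10 | step 4 | 1-[3,4,5-tribromo-2-(3,5-dibromo-2-methoxyphenoxy)phenyl]ethan-1-one | COc1c(Br)cc(Br)cc1Oc1c(C(C)=O)cc(Br)c(Br)c1Br
F11 | step 4 | 3,4,5-tribromo-2-(3,5-dibromo-2-methoxyphenoxy)phenyl acetate | COc1c(Br)cc(Br)cc1Oc1c(OC(C)=O)cc(Br)c(Br)c1Br
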